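**Plan**

Cuts: (a) the C8–CH2 bond of the ring A prenyl group, back to a 7-O-(1,1-dimethylallyl) ether. (b) The C2–C1' bond between ring C and ring B, back to a 4-chromone and an arylboronic acid. (c) The O–C(CH3)2 bond of the chromene ring, back to the isomeric 2-isopropenyl-2,3-dihydrobenzofuran. (d) That five-membered ring, back to an ortho-iodophenol and isoprene.
Enabling feature: the chromene ring holds the array aryl–O–C(CH3)2–CH=CH–aryl, an allyl aryl ether. The same oxygen and the same five carbons also form a dihydrofuran ring with one exocyclic isopropenyl carbon, and its O–C2 bond is allylic too. The two η3-allyl palladium species differ only by loss and return of Pd–H, so the ring can grow by that carbon without an oxidant that would endanger the prenyl groups.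
Forward order: ring B is bought, then C-prenylated, annulated with isoprene (five-membered O-ring), ring-expanded (six-membered O-ring) and borylated. Rings A and C are bought as 7-hydroxychromone. The halves are joined at C2–C1'. A final Claisen shift places the C8 prenyl group and frees the 7-OH, so no protecting group is used.
Stereochemistry: the only stereocentre, C2 (S), comes from the chiral diphosphine on rhodium in the 1,4-addition. The racemic centre of the dihydrofuran is erased in the ring expansion.

Key step: step 3

Assumption: the (S)-configured biaryl diphosphine is taken to send the aryl group to the Re face of C2 of the chromone, as (S)-BINAP-type ligands do with cyclic enones. If the sense were opposite, the (R)-ligand would be used.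

**Step 1**
Reactants: 1 4-chloro-2-iodophenol; 2 1-bromo-3-methylbut-2-ene (prenyl bromide)
Product: 3 4-chloro-2-iodo-6-(3-methylbut-2-en-1-yl)phenol
Conditions: NaH (1.05 equiv), toluene, 0 °C to rt; then 2 (1.1 equiv), rt to 40 °C
Reagents that add atoms: none
Why: Ortho-C-alkylation of a phenoxide (SN2 at the primary carbon of 2): the poorly solvated sodium phenoxide ion pair in toluene shields oxygen and favours attack from the ring carbon, and since chlorine blocks the para position and iodine one ortho position only C6 can be alkylated, the O-prenyl ether being a separable side product.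

**Step 2**
Reactants: 3 4-chloro-2-iodo-6-(3-methylbut-2-en-1-yl)phenol; 4 2-methylbuta-1,3-diene (isoprene)
Product: 5 (±)-5-chloro-7-(3-methylbut-2-en-1-yl)-2-(prop-1-en-2-yl)-2,3-dihydro-1-benzofuran
Conditions: Pd(OAc)2 (5 mol %), n-Bu4NCl (1 equiv), Na2CO3 (2 equiv), 4 (5 equiv), DMF, sealed tube, 90 °C
Reagents that add atoms: none
Why: Larock heteroannulation of a 1,3-diene: oxidative addition takes place only at the carbon–iodine bond, the aryl group adds to the unsubstituted vinyl terminus of 4, and the phenoxide closes the five-membered ring 5-exo on the inner terminus of the resulting η3-allyl palladium species, which leaves the isopropenyl group exocyclic, the new stereocentre being formed as a racemate that step 3 erases.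

**Step 3**
Reactants: 5 (±)-5-chloro-7-(3-methylbut-2-en-1-yl)-2-(prop-1-en-2-yl)-2,3-dihydro-1-benzofuran
Product: 7 6-chloro-2,2-dimethyl-8-(3-methylbut-2-en-1-yl)-2H-chromene, via dienylphenol 6 (not isolated)
Conditions: Pd(PPh3)4 (5 mol %), PhCO2H (10 mol %), degassed toluene, 100 °C
Reagents that add atoms: none
Why: Proposed new method: zerovalent palladium should ionise the allylic O–C2 bond of 5, helped by benzoic acid and by the chlorophenoxide leaving group, to an η3-allyl complex that loses the benzylic C3–H as Pd–H and gives dienylphenol 6; Pd–H then returns to the terminal CH2 of the diene and forms the aryl-conjugated η3-allyl complex C(CH3)2–CH–CH(aryl), whose tertiary terminus is attacked by the phenol oxygen. The closest known reaction types are the palladium-catalysed 1,4-elimination of allylic acetates and allyl phenyl ethers to 1,3-dienes, the Pd(PPh3)4/carboxylic acid hydroalkoxylation of dienes and alkynes through η3-allyl intermediates, and the Tsuji–Trost closure of 2-hydroxycinnamyl esters to 2H-chromenes; the new element is their merger into a redox-neutral one-carbon ring expansion of a 2-alkenyl-2,3-dihydrobenzofuran. The six-membered ring closes in a formal 6-endo-trig mode on the allyl unit after η3–η1–η3 rotation about the CH–CH(aryl) bond has brought the aryl group into the anti position, and attack at the benzylic terminus would need a four-membered ring, so only the O–C(CH3)2 bond can form. No stereocentre is made and the racemic C2 centre of 5 is erased. The step needs (a) ionisation in preference to Pd–H migration of the isopropenyl double bond into the five-membered ring, secured by the low acid loading and by the faster insertion of a 1,3-diene than of a 1,1-disubstituted alkene, (b) an untouched C–Cl bond and prenyl group, secured by the PPh3 ligand and by the trisubstitution of that alkene, and (c) a downhill end point, which holds because every step is reversible and the styrene-conjugated, less strained chromene 7 should be the most stable cyclic ether within this manifold.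

**Step 4**
Reactants: 7 6-chloro-2,2-dimethyl-8-(3-methylbut-2-en-1-yl)-2H-chromene
Product: 9 [2,2-dimethyl-8-(3-methylbut-2-en-1-yl)-2H-chromen-6-yl]boronic acid, via pinacol boronate 8 (not isolated)
Conditions: Pd2(dba)3 (1 mol %), XPhos (4 mol %), B2pin2 (1.2 equiv), KOAc (3 equiv), 1,4-dioxane, 110 °C; filter, concentrate; then NaIO4 (4 equiv), NH4OAc (4 equiv), acetone/H2O 1:1, rt
Reagents that add atoms: bis(pinacolato)diboron CC1(C)OB(OC1(C)C)B1OC(C)(C)C(C)(C)O1; water O
Why: Miyaura borylation of an aryl chloride, made possible by the bulky electron-rich biaryl phosphine, followed by periodate cleavage of the pinacol ester, with no hydride source present so that the alkenes persist and with any ionisation of the chromene ether by zerovalent palladium able only to fall back to the chromene.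

**Step 5**
Reactants: 10 2-methylbut-3-en-2-ol
Product: 11 methyl 2-methylbut-3-en-2-yl carbonate
Conditions: n-BuLi (1.05 equiv), THF, −78 to 0 °C; then ClCO2Me (1.1 equiv), 0 °C to rt
Reagents that add atoms: methyl chloroformate COC(=O)Cl
Why: O-acylation of a lithium tert-alkoxide by a chloroformate, the standard access to tertiary allylic carbonates.

**Step 6**
Reactants: 11 methyl 2-methylbut-3-en-2-yl carbonate; 12 7-hydroxy-4H-chromen-4-one
Product: 13 7-[(2-methylbut-3-en-2-yl)oxy]-4H-chromen-4-one
Conditions: Pd(PPh3)4 (2 mol %), THF, 0 °C to rt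
Reagents that add atoms: none
Why: Decarboxylative Tsuji–Trost O-allylation: ionisation of 11 releases methoxide, which deprotonates the acidic phenol 12, and the phenoxide attacks the more substituted terminus of the 1,1-dimethylallyl palladium cation under kinetic control, low temperature and short contact keeping the tertiary ether from re-ionising to the linear prenyl ether.

**Step 7**
Reactants: 9 [2,2-dimethyl-8-(3-methylbut-2-en-1-yl)-2H-chromen-6-yl]boronic acid; 13 7-[(2-methylbut-3-en-2-yl)oxy]-4H-chromen-4-one
Product: 14 (2S)-2-[2,2-dimethyl-8-(3-methylbut-2-en-1-yl)-2H-chromen-6-yl]-7-[(2-methylbut-3-en-2-yl)oxy]-2,3-dihydro-4H-chromen-4-one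
Conditions: [RhCl(C2H4)2]2 (1.5 mol %), (S)-MeO-F12-BIPHEP = (S)-2,2'-bis[bis(3,4,5-trifluorophenyl)phosphino]-6,6'-dimethoxy-1,1'-biphenyl (3.3 mol %), aq KOH (10 mol %), 9 (1.5 equiv), toluene/H2O 10:1, 20 °C
Reagents that add atoms: none
Why: Hayashi–Miyaura asymmetric 1,4-addition of an arylboronic acid to a 4-chromone: the aryl–rhodium species held by the axially chiral, electron-poor (S)-diphosphine should insert the C2=C3 bond from the Re face of C2 because a P-aryl group of the ligand blocks the Si face, which sets 2S, and fast hydrolysis of the oxa-π-allyl rhodium enolate at 20 °C forestalls β-elimination of the ring phenoxide, while the isolated alkenes and the tertiary allyl ether are not acceptors.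

**Step 8**
Reactants: 14 (2S)-2-[2,2-dimethyl-8-(3-methylbut-2-en-1-yl)-2H-chromen-6-yl]-7-[(2-methylbut-3-en-2-yl)oxy]-2,3-dihydro-4H-chromen-4-one
Product: 16 (2S)-2-[2,2-dimethyl-8-(3-methylbut-2-en-1-yl)-2H-chromen-6-yl]-7-hydroxy-8-(3-methylbut-2-en-1-yl)-2,3-dihydro-4H-chromen-4-one, via ortho-dienone 15 (not isolated)
Conditions: Eu(fod)3 (10 mol %), acid-free CHCl3, 50 °C
Reagents that add atoms: none
Why: Lewis-acid-accelerated aromatic Claisen rearrangement: the [3,3] shift inverts the 1,1-dimethylallyl unit into a prenyl group and should go to C8 rather than C6 because C8 lies between the two ring oxygens and the C7–C8 bond has the higher double-bond character, tautomerisation of 15 then frees the 7-OH, and the base-free medium leaves C2 untouched since that centre racemises only through enolate formation and opening of ring C.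

**Compound list**

1 | 4-chloro-2-iodophenol | Oc1ccc(Cl)cc1I | starting material
2 | 1-bromo-3-methylbut-2-ene (prenyl bromide) | CC(C)=CCBr | starting material
3 | 4-chloro-2-iodo-6-(3-methylbut-2-en-1-yl)phenol | CC(C)=CCc1cc(Cl)cc(I)c1O | intermediate
4 | 2-methylbuta-1,3-diene (isoprene) | C=CC(C)=C | starting material
5 | (±)-5-chloro-7-(3-methylbut-2-en-1-yl)-2-(prop-1-en-2-yl)-2,3-dihydro-1-benzofuran (racemate) | CC(C)=CCc1cc(Cl)cc2c1OC(C(C)=C)C2 | intermediate
6 | 4-chloro-2-[(1E)-3-methylbuta-1,3-dien-1-yl]-6-(3-methylbut-2-en-1-yl)phenol (not isolated) | CC(C)=CCc1cc(Cl)cc(/C=C/C(C)=C)c1O | intermediate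
7 | 6-chloro-2,2-dimethyl-8-(3-methylbut-2-en-1-yl)-2H-chromene | CC(C)=CCc1cc(Cl)cc2c1OC(C)(C)C=C2 | intermediate
8 | 2-[2,2-dimethyl-8-(3-methylbut-2-en-1-yl)-2H-chromen-6-yl]-4,4,5,5-tetramethyl-1,3,2-dioxaborolane (not isolated) | CC(C)=CCc1cc(B3OC(C)(C)C(C)(C)O3)cc2c1OC(C)(C)C=C2 | intermediate
9 | [2,2-dimethyl-8-(3-methylbut-2-en-1-yl)-2H-chromen-6-yl]boronic acid | CC(C)=CCc1cc(B(O)O)cc2c1OC(C)(C)C=C2 | intermediate
10 | 2-methylbut-3-en-2-ol | CC(C)(O)C=C | starting material
11 | methyl 2-methylbut-3-en-2-yl carbonate | COC(=O)OC(C)(C)C=C | intermediate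
12 | 7-hydroxy-4H-chromen-4-one | O=c1ccoc2cc(O)ccc12 | starting material
13 | 7-[(2-methylbut-3-en-2-yl)oxy]-4H-chromen-4-one | C=CC(C)(C)Oc1ccc2c(=O)ccoc2c1 | intermediate
14 | (2S)-2-[2,2-dimethyl-8-(3-methylbut-2-en-1-yl)-2H-chromen-6-yl]-7-[(2-methylbut-3-en-2-yl)oxy]-2,3-dihydro-4H-chromen-4-one | CC(C)=CCc1cc([C@@H]2CC(=O)c3ccc(OC(C)(C)C=C)cc3O2)cc2c1OC(C)(C)C=C2 | intermediate
15 | (2S)-2-[2,2-dimethyl-8-(3-methylbut-2-en-1-yl)-2H-chromen-6-yl]-8-(3-methylbut-2-en-1-yl)-2,3-dihydro-4H-chromene-4,7(8H)-dione (ortho-dienone, C8 unassigned, not isolated) | CC(C)=CCc1cc([C@@H]2CC(=O)C3=C(O2)C(CC=C(C)C)C(=O)C=C3)cc2c1OC(C)(C)C=C2 | intermediate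
16 | (2S)-2-[2,2-dimethyl-8-(3-methylbut-2-en-1-yl)-2H-chromen-6-yl]-7-hydroxy-8-(3-methylbut-2-en-1-yl)-2,3-dihydro-4H-chromen-4-one (CNP0110366.1) | CC(C)=CCc1cc([C@@H]2CC(=O)c3ccc(O)c(CC=C(C)C)c3O2)cc2c1OC(C)(C)C=C2 | target

**Count**

Total step count: 8.
Longest linear sequence: 6 (steps 1, 2, 3, 4, 7, 8).

**Steps most likely to fail**

Step 3 (labelled step). Three things may go wrong:
- Ionisation of the secondary allyl aryl ether may be slow.
- Palladium hydride may walk the isopropenyl double bond into the five-membered ring, with aromatisation.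
- The sequence may stall at the open diene stage, with oligomerisation.

The fallback uses known chemistry, sets out from 3 and 10 and comes back at 7. A Heck reaction at the carbon–iodine bond of 3 with 10 (Pd(OAc)2, n-Bu4NCl, NaHCO3, DMF, 80 °C) should give 4-chloro-2-[(1E)-3-hydroxy-3-methylbut-1-en-1-yl]-6-(3-methylbut-2-en-1-yl)phenol F1. Warming with pyridinium p-toluenesulfonate in toluene ionises the tertiary allylic alcohol. The phenol oxygen then closes on the allyl cation with loss of water to give 7. The O-ring is then built directly in its final size.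

Step 7. Three things may go wrong:
- The ring phenoxide may β-eliminate from the rhodium enolate, which opens ring C.
- A second aryl addition may occur at the ketone.
- Facial selectivity may be insufficient on the donor-substituted chromone.

The fallback moves the source of chirality from C–C bond formation to a kinetic resolution. It sets out from 9 and 13 and comes back at 14. An achiral 1,4-addition ([Rh(OH)(cod)]2, dioxane/H2O, 40 °C) should give rac-2-[2,2-dimethyl-8-(3-methylbut-2-en-1-yl)-2H-chromen-6-yl]-7-[(2-methylbut-3-en-2-yl)oxy]-2,3-dihydro-4H-chromen-4-one F2. Asymmetric transfer hydrogenation follows, with RuCl(p-cymene)[(R,R)-TsDPEN] and HCO2H/Et3N in EtOAc at rt, stopped near half conversion. It should reduce the matched 2R enantiomer to (2R,4R)-2-[2,2-dimethyl-8-(3-methylbut-2-en-1-yl)-2H-chromen-6-yl]-7-[(2-methylbut-3-en-2-yl)oxy]-3,4-dihydro-2H-chromen-4-ol F3 and leave 14, which is separated by chromatography.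

Step 8. Three things may go wrong:
- The allyl unit may migrate to C6 instead of C8.
- The Lewis acid may ionise the tertiary ether, with loss of the C5 unit.
- C2 may partly racemise through reversible opening of ring C.

The fallback runs the sigmatropic shift before the stereocentre exists. It sets out from 13 and comes back at 16.
- Thermal Claisen rearrangement of 13 (N,N-diethylaniline, 130 °C) should give 7-hydroxy-8-(3-methylbut-2-en-1-yl)-4H-chromen-4-one F4.
- TBSCl and imidazole in DMF give 7-[(tert-butyldimethylsilyl)oxy]-8-(3-methylbut-2-en-1-yl)-4H-chromen-4-one F5.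
- The rhodium-catalysed addition of 9 under the conditions of step 7 gives (2S)-7-[(tert-butyldimethylsilyl)oxy]-2-[2,2-dimethyl-8-(3-methylbut-2-en-1-yl)-2H-chromen-6-yl]-8-(3-methylbut-2-en-1-yl)-2,3-dihydro-4H-chromen-4-one F6.
- Et3N·3HF in THF at rt removes the silyl group without base and gives 16.

**Further compounds**

F1 | step 3 | 4-chloro-2-[(1E)-3-hydroxy-3-methylbut-1-en-1-yl]-6-(3-methylbut-2-en-1-yl)phenol | CC(C)=CCc1cc(Cl)cc(/C=C/C(C)(C)O)c1O
F2 | step 7 | rac-2-[2,2-dimethyl-8-(3-methylbut-2-en-1-yl)-2H-chromen-6-yl]-7-[(2-methylbut-3-en-2-yl)oxy]-2,3-dihydro-4H-chromen-4-one | CC(C)=CCc1cc(C2CC(=O)c3ccc(OC(C)(C)C=C)cc3O2)cc2c1OC(C)(C)C=C2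
F3 | step 7 | (2R,4R)-2-[2,2-dimethyl-8-(3-methylbut-2-en-1-yl)-2H-chromen-6-yl]-7-[(2-methylbut-3-en-2-yl)oxy]-3,4-dihydro-2H-chromen-4-ol | CC(C)=CCc1cc([C@H]2C[C@@H](O)c3ccc(OC(C)(C)C=C)cc3O2)cc2c1OC(C)(C)C=C2
F4 | step 8 | 7-hydroxy-8-(3-methylbut-2-en-1-yl)-4H-chromen-4-one | CC(C)=CCc1c(O)ccc2c(=O)ccoc12
F5 | step 8 | 7-[(tert-butyldimethylsilyl)oxy]-8-(3-methylbut-2-en-1-yl)-4H-chromen-4-one | CC(C)=CCc1c(O[Si](C)(C)C(C)(C)C)ccc2c(=O)ccoc12
F6 | step 8 | (2S)-7-[(tert-butyldimethylsilyl)oxy]-2-[2,2-dimethyl-8-(3-methylbut-2-en-1-yl)-2H-chromen-6-yl]-8-(3-methylbut-2-en-1-yl)-2,3-dihydro-4H-chromen-4-one | CC(C)=CCc1cc([C@@H]2CC(=O)c3ccc(O[Si](C)(C)C(C)(C)C)c(CC=C(C)C)c3O2)cc2c1OC(C)(C)C=C2
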